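## Structural features

The target is a flavonol: a 4H-chromen-4-one (benzene ring A fused to pyranone ring C through C4a and C8a) that carries a 3,4,5-trimethoxyphenyl ring B on C2 through the C2–C1' bond. It is flat and achiral, so no stereocenters stand next to each other or anywhere else; the problem is one of regiochemistry on ring A and of telling the oxygens apart. Ring A is a 1,2,3,5-tetraoxygenated benzene: O1 on C8a, methoxy on C8 and C7, hydrogen on C6, a free hydroxyl on C5 and the acyl carbon C4 on C4a. The fragile points are three. The 3-hydroxy enone of ring C is easily oxidized in base and air. The hydrogen-bonded 5-hydroxyl next to C4=O allows acid-induced opening and re-closure of ring C to the 5,6,7-isomer (Wessely–Moser rearrangement). The five methyl ethers must survive when O5 is unmasked. The real difficulty is to obtain ring A with the 5,7,8 pattern and with O5 distinguishable from O7 and O8, because phenols of this pattern are not stock chemicals. The key step uses the fact that the six carbons of ring A read O, O, O, H, O, H in the order C8a, C8, C7, C6, C5, C4a. This is the pattern that a vinylketene with two enol ether oxygens and an alkoxyacetylene write: the ketene carbon becomes C8a, the alkyne carbons become C4a and C5, and O5 arrives with its own alkyl group.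

## Logic of the disconnections

22 to 21: the O5–H bond is traced back to an O5–ethyl bond. The free 5-hydroxyl is unmasked last because it is the group that permits ring C isomerization and would interfere with the C3 oxidation. The gain is that every earlier intermediate is a fully O-alkylated, robust flavonoid. The demand is a dealkylation that touches only the ether peri to C4=O.

21 to 19: the C3–O bond is cut. Without O3 the flavone is reachable from an alkynoate and a phenol. The gain is that ring C needs no oxygenated two-carbon unit. The demand is an oxidant that attacks C2=C3 and spares two electron-rich arenes.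

19 to 18 to 17: the C4–C4a bond is cut (acyl–arene), and 18 is the acid of ester 17. Cutting here uses the fact that C4a is the only free carbon ortho to O1, so the 5,7,8 pattern cannot scramble. The gain is an acyclic aryl vinyl ether. The demand is an acylation strong enough for a conjugated acid yet mild to six aryl ethers.

17 to 13 and 16: the O1–C2 bond is cut. This splits the molecule into a ring A phenol and a ring B alkynoate of similar size. The demand is conjugate addition of a hindered phenoxide to an arylpropiolate; alkene geometry is not critical because it equilibrates in the next acid step.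

16 to 14: the bond between the alkyne carbon and the ester carbon is cut. This reduces ring B to a commercial aryl alkyne; the forward step is acetylide acylation.

13 to 7 and 8: three ring bonds are cut, C8a–C4a, C5–C6 and C8–C8a. Ring A is reduced to a four-carbon diazo enone that holds O7 and O8 and a two-carbon ynol ether that holds O5 with a distinct alkyl group. The gain is the loss of the whole aromatic ring and of the oxygen differentiation problem. The demand is that the ketene–alkyne addition has a single orientation and that the ketene is trapped by 8 faster than by anything else. The Z enol ether of 7 is kept so that the terminal methoxy group lies on the outside during ring closure.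

7 to 5 to 4: the bond between the acyl carbon and the diazomethyl carbon is cut, and 5 is the acid of ester 4. The forward acylation uses TMSCHN2 and not diazomethane, which removes the explosion hazard from the route. The demand is that the acid chloride of an enol ether survives its own formation.

4 to 1 and 2: the C2=C3 bond of the acrylate and the O–CH3 bond on O3 are cut. This leads to two bulk esters. The forward demands are a crossed Claisen condensation with a single enolizable partner and O- over C-methylation.

## Other disconnections considered

Alternative 1: The bond cut is C8a–O1, so ring C is closed last onto a ring A bought as a benzene. Forward, diketone A2 (2-(benzyloxy)-1-(2,4,5-trimethoxyphenyl)-3-(3,4,5-trimethoxyphenyl)propane-1,3-dione) would be oxidized with the trivalent iodine reagent PhI(OCOCF3)2 and BF3·OEt2 in hexafluoroisopropanol. The 2,4,5-trimethoxyphenyl ring is expected to give up one electron, the enol oxygen on the ring B side adds to C8a, and loss of a second electron and a proton would give A1 (3-(benzyloxy)-5,7,8-trimethoxy-2-(3,4,5-trimethoxyphenyl)-4H-chromen-4-one).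
- In its favour: ring A comes from the cheap arene A3 (1,2,4-trimethoxybenzene). C8a is the only C–H ortho to the acyl group, so the 5,7,8 pattern is set by the starting material. O3 is present from the start. The target would be reached in about five steps (acylation of A3, C-aroylation to A2, cyclization, removal of benzyl and of the 5-methyl group, both conceivable with BCl3).
- Against it here: the 5- and 8-methoxy groups of the ring to be oxidized are para to each other, the arrangement such oxidants convert into para-quinones by oxidative demethylation. Attack at the methoxy-bearing ortho carbon is a second path. Ring B and the benzylic ether are further oxidizable sites, and the other enol oxygen could close on ring B to give an isomeric flavone.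
- Comparison: on structure the plans are equal, since neither relies on a directing effect for the ring A pattern. On mechanism the alternative rests on the chemoselectivity of a strong one-electron oxidant toward the most electron-rich substrate of the sequence, whereas the pericyclic cascade chosen has a reactivity question but hardly a selectivity question. On step economy, on early placement of O3 and on avoiding a diazo compound and a lamp, the alternative is the better plan.

Alternative 2: The bond cut is C4–C4a. Forward, acid A5 ((Z)-3-(2,3,5-trimethoxyphenoxy)-3-(3,4,5-trimethoxyphenyl)acrylic acid) in P2O5/MeSO3H would form an acylium ion that attacks C4a and closes ring C to flavone A4 (5,7,8-trimethoxy-2-(3,4,5-trimethoxyphenyl)-4H-chromen-4-one).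
- In its favour: an acid-mediated acylation of a very electron-rich arene at the only free carbon ortho to the aryl oxygen, with no oxidant and no ambiguity. A5 would come in two steps from phenol A6 (2,3,5-trimethoxyphenol) and propiolate 16.
- Against it here: A6 is not a stock phenol. One terminal oxygen of a 1,2,3,5-tetraoxygenated benzene must be set free selectively, which means a protect, Dakin, methylate, deprotect sequence of about four steps from a hydroxydimethoxybenzaldehyde. A4 still lacks O3 and needs the same C3 oxidation as here. O5, O7 and O8 all carry methyl.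
- Comparison: on ring C the two plans are identical in mechanism, because the same closure is step 8 of the chosen plan; they differ only in the origin of ring A. On step count they are about equal (about four steps to A6, four to 13). The alternative is the better plan on robustness and safety (no diazo ketone, no photochemistry) and on the last step, since a 5-methyl ether should cleave under chelation control more readily than a 5-ethyl ether. The chosen plan is better only in that ring A is built from three simple open-chain pieces with O5 introduced separately, so the O5 substituent can be varied through the alkyne.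

Alternative 3: The cut is O1–C2, with ring C traced back to a five-membered ring in aurone A8 ((Z)-4,6,7-trimethoxy-2-(3,4,5-trimethoxybenzylidene)benzofuran-3(2H)-one). Forward, Br2 would add to the exocyclic alkene to give dibromide A9 (2-bromo-2-[bromo(3,4,5-trimethoxyphenyl)methyl]-4,6,7-trimethoxybenzofuran-3(2H)-one). KOH in ethanol would then open the furanone and let the phenoxide displace the benzylic bromide, forming O1–C2 and flavonol A7 (3-hydroxy-5,7,8-trimethoxy-2-(3,4,5-trimethoxyphenyl)-4H-chromen-4-one) (Auwers synthesis).
- In its favour: ring C and O3 arrive in one operation, so no separate C3 oxidation is needed; on this point it is better than the chosen plan. A8 is one aldol condensation away from coumaranone A10 (4,6,7-trimethoxybenzofuran-3(2H)-one) and aldehyde A11 (3,4,5-trimethoxybenzaldehyde).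
- Against it here: Br2 meets two very electron-rich rings, and C6–H of ring A (between two methoxy groups) is likely to be brominated in competition with the electron-poor alkene. With hydroxide the dibromide can also eliminate and return an aurone. A10 must be made from phenol A6 by chloroacetylation and ring closure, so the ring A problem of alternative 2 returns with two more steps.
- Comparison: on structure it solves O3 more directly than the chosen plan but ring A no better than alternative 2. On mechanism it depends on ionic halogen chemistry of uncertain chemoselectivity here, while the chosen plan uses no electrophilic halogen. On step economy it comes to about ten steps, equal to the chosen plan. The final dealkylation next to a free 3-hydroxyl is the same problem in both, with methyl slightly easier than ethyl.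

Key step: step 4

Remark: the Z geometry of 4 to 7 is assumed as the thermodynamic one; either geometry would serve, because the alkene carbon concerned ends as aromatic C8.
Remark: phenol 13 is named with lowest locants; the same compound can be numbered 3-ethoxy-5,6-dimethoxyphenol.

## Route

Step 1
Reactants: 1 methyl methoxyacetate; 2 methyl formate
Product: 4 methyl (Z)-2,3-dimethoxyacrylate, via sodium enolate 3 (not isolated)
Conditions: NaOMe, 2 (excess), MTBE, 0 °C to rt; then Me2SO4, DMF, 0 °C to rt; aq. NH3 quench
Reagents that add atoms: dimethyl sulfate, COS(=O)(=O)OC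
Why: Crossed Claisen condensation: 2 has no α-hydrogen, so only the enolate of 1 forms, and the stabilized formyl enolate 3 pulls the equilibrium through. The hard electrophile dimethyl sulfate should methylate the formyl oxygen, and the Z enol ether (3-methoxy trans to the ester) is the expected isomer; no stereocenter is formed.

Step 2
Reactants: 4 methyl (Z)-2,3-dimethoxyacrylate
Product: 5 (Z)-2,3-dimethoxyacrylic acid
Conditions: LiOH·H2O, THF/H2O, 0 °C to rt; then 1 M HCl to pH 3, 0 °C
Reagents that add atoms: lithium hydroxide, [Li+].[OH-]
Why: Ordinary ester saponification; β-alkoxyacrylates are vinylogous carbonates that tolerate cold hydroxide, and brief cold acidification should spare the enol ether.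

Step 3
Reactants: 5 (Z)-2,3-dimethoxyacrylic acid
Product: 7 (Z)-1-diazo-3,4-dimethoxybut-3-en-2-one, via acid chloride 6 (not isolated)
Conditions: (COCl)2, DMF (cat.), CH2Cl2, 0 °C to rt, evaporate; then TMSCHN2 (2 M in hexanes, 2.2 equiv), THF/MeCN, 0 °C to rt
Reagents that add atoms: (trimethylsilyl)diazomethane, C[Si](C)(C)C=[N+]=[N-]
Why: Acylation of a diazoalkane by an acid chloride (first stage of the Arndt–Eistert sequence), with non-explosive TMSCHN2 in place of diazomethane; chloride removes the silyl group from the acyldiazonium intermediate. The push–pull alkene of 6 is a poor dipolarophile and 6 has no α-hydrogen, so neither pyrazoline nor ketene formation should compete.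

Step 4
Reactants: 7 (Z)-1-diazo-3,4-dimethoxybut-3-en-2-one; 8 ethoxyacetylene
Product: 13 5-ethoxy-2,3-dimethoxyphenol, via vinylketene 9 (not isolated), via vinylcyclobutenone 10 (not isolated), via dienylketene 11 (not isolated), via cyclohexadienone 12 (not isolated)
Conditions: hν (254 nm, low-pressure Hg lamps, quartz), 8 (3 equiv), ClCH2CH2Cl (degassed), 25 °C; then 80 °C
Reagents that add atoms: none
Why: Light expels N2 from 7 and the dimethoxyvinyl group shifts to the diazo carbon (photochemical Wolff rearrangement), giving vinylketene 9. The nucleophilic CH carbon of ynol ether 8 attacks the ketene carbonyl carbon and the oxygen-bearing alkyne carbon closes on the ketene CH in a regiospecific (2+2) cycloaddition (four-membered ring; C8a–C4a and C5–C6), giving 10. Reversible four-electron conrotatory opening of 10, under the light or at 80 °C, gives dienylketene 11; ring A then closes by six-electron disrotatory electrocyclization between the ketene carbon and the terminal methoxy-bearing carbon (C8–C8a) to dienone 12, which tautomerizes irreversibly to 13. The closest known reaction is the Danheiser benzannulation in its diazo ketone version with alkoxy- and siloxyacetylenes; only the doubly methoxylated vinylketene is new, and its oxygen lone pairs are not conjugated with the in-plane C=O π* orbital that the alkyne attacks, so its electrophilicity should be retained. The one selectivity needed is the orientation of the (2+2) step, and the polarization of 8 secures it: ethoxy ends meta to the new hydroxyl (future O5 and O1) and C4a is left as the only free ortho carbon. The Z enol ether keeps the terminal methoxy group on the outside of the transition state for ring closure. An excess of volatile 8 should keep 9 from acylating the phenol already formed. No stereocenter remains: the sp3 carbons of 10 and 12 are racemic and are lost on aromatization.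

Step 5
Reactants: 14 5-ethynyl-1,2,3-trimethoxybenzene
Product: 16 methyl 3-(3,4,5-trimethoxyphenyl)prop-2-ynoate, via lithium acetylide 15 (not isolated)
Conditions: n-BuLi, THF, −78 °C; then ClCO2Me, −78 °C to rt
Reagents that add atoms: methyl chloroformate, COC(=O)Cl
Why: Deprotonation of a terminal alkyne and C-acylation of the acetylide with a chloroformate, a standard preparation of arylpropiolates.

Step 6
Reactants: 13 5-ethoxy-2,3-dimethoxyphenol; 16 methyl 3-(3,4,5-trimethoxyphenyl)prop-2-ynoate
Product: 17 methyl (Z)-3-(5-ethoxy-2,3-dimethoxyphenoxy)-3-(3,4,5-trimethoxyphenyl)acrylate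
Conditions: K2CO3 (0.3 equiv), DMF, 80 °C
Reagents that add atoms: none
Why: Base-mediated conjugate addition of a phenoxide to an arylpropiolate (oxa-Michael addition) forms O1–C2. Anti addition should place the aryloxy group cis to the ester (Z); any E isomer is tolerated because the two interconvert in the acid of step 8.

Step 7
Reactants: 17 methyl (Z)-3-(5-ethoxy-2,3-dimethoxyphenoxy)-3-(3,4,5-trimethoxyphenyl)acrylate
Product: 18 (Z)-3-(5-ethoxy-2,3-dimethoxyphenoxy)-3-(3,4,5-trimethoxyphenyl)acrylic acid
Conditions: NaOH (2 M aq), EtOH, 60 °C; then 1 M HCl
Reagents that add atoms: sodium hydroxide, [Na+].[OH-]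
Why: Ester saponification; hydroxide should attack the ester carbonyl and not the hindered, donor-substituted C3, so the aryloxy group stays in place.

Step 8
Reactants: 18 (Z)-3-(5-ethoxy-2,3-dimethoxyphenoxy)-3-(3,4,5-trimethoxyphenyl)acrylic acid
Product: 19 5-ethoxy-7,8-dimethoxy-2-(3,4,5-trimethoxyphenyl)-4H-chromen-4-one
Conditions: P2O5/MeSO3H (1:10 w/w), rt to 50 °C
Reagents that add atoms: none
Why: Intramolecular Friedel–Crafts acylation: the acylium ion attacks C4a, the only free carbon ortho to O1, which is activated by O1, the ortho ethoxy and the para methoxy group, so the 5,7,8 pattern cannot scramble. Acid equilibrates the alkene geometry, and six-membered closure on ring A should outrun five-membered closure on ring B to an indenone.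

Step 9
Reactants: 19 5-ethoxy-7,8-dimethoxy-2-(3,4,5-trimethoxyphenyl)-4H-chromen-4-one
Product: 21 5-ethoxy-3-hydroxy-7,8-dimethoxy-2-(3,4,5-trimethoxyphenyl)-4H-chromen-4-one, via flavone epoxide 20 (not isolated)
Conditions: dimethyldioxirane (ca. 0.08 M in acetone, 3 equiv), CH2Cl2, 0 °C to rt, dark; then p-TsOH·H2O (cat.), CH2Cl2, rt
Reagents that add atoms: dimethyldioxirane, CC1(C)OO1
Why: Electrophilic epoxidation of the enol ether-like C2=C3 bond of a fully O-alkylated flavone, then acid-catalysed opening of 20 to the C2 oxocarbenium ion and loss of H3, is a known passage from flavones to flavonols. Neutral conditions and the electron-withdrawing C4=O should protect the alkoxyarenes; the two stereocenters of 20 are transient.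

Step 10
Reactants: 21 5-ethoxy-3-hydroxy-7,8-dimethoxy-2-(3,4,5-trimethoxyphenyl)-4H-chromen-4-one
Product: 22 3,5-dihydroxy-7,8-dimethoxy-2-(3,4,5-trimethoxyphenyl)-4H-chromen-4-one
Conditions: BCl3 (1 M in CH2Cl2, 3 equiv), CH2Cl2, −78 °C to 0 °C; then MeOH, aq. NaHCO3
Reagents that add atoms: none
Why: Chelation-controlled ether cleavage: boron held between C4=O and O5 activates only the peri ether, and chloride removes the ethyl group as chloroethane, while the five unchelated methyl ethers should remain. Low temperature and a non-protic Lewis acid avoid ring C opening (Wessely–Moser isomerization) of the 5-hydroxyflavonol.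

## Compound list

1 | methyl methoxyacetate | COCC(=O)OC | starting material
2 | methyl formate | COC=O | starting material
3 | sodium 2,3-dimethoxy-3-oxoprop-1-en-1-olate (enolate geometry not fixed) | [Na+].[O-]C=C(OC)C(=O)OC | intermediate
4 | methyl (Z)-2,3-dimethoxyacrylate | CO/C=C(\OC)C(=O)OC | intermediate
5 | (Z)-2,3-dimethoxyacrylic acid | CO/C=C(\OC)C(=O)O | intermediate
6 | (Z)-2,3-dimethoxyacryloyl chloride | CO/C=C(\OC)C(=O)Cl | intermediate
7 | (Z)-1-diazo-3,4-dimethoxybut-3-en-2-one | CO/C=C(\OC)C(=O)C=[N+]=[N-] | intermediate
8 | ethoxyacetylene | CCOC#C | starting material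
9 | (Z)-3,4-dimethoxybuta-1,3-dien-1-one | CO/C=C(\OC)C=C=O | intermediate
10 | 4-[(Z)-1,2-dimethoxyethenyl]-3-ethoxycyclobut-2-en-1-one (racemic) | CCOC1=CC(=O)C1/C(OC)=C/OC | intermediate
11 | (3E,5Z)-3-ethoxy-5,6-dimethoxyhexa-1,3,5-trien-1-one | O=C=C/C(OCC)=C\C(OC)=C\OC | intermediate
12 | 3-ethoxy-5,6-dimethoxycyclohexa-2,4-dien-1-one (racemic) | CCOC1=CC(=O)C(OC)C(OC)=C1 | intermediate
13 | 5-ethoxy-2,3-dimethoxyphenol (also numbered 3-ethoxy-5,6-dimethoxyphenol) | CCOc1cc(O)c(OC)c(OC)c1 | intermediate
14 | 5-ethynyl-1,2,3-trimethoxybenzene | C#Cc1cc(OC)c(OC)c(OC)c1 | starting material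
15 | lithium (3,4,5-trimethoxyphenyl)acetylide | [Li]C#Cc1cc(OC)c(OC)c(OC)c1 | intermediate
16 | methyl 3-(3,4,5-trimethoxyphenyl)prop-2-ynoate | COC(=O)C#Cc1cc(OC)c(OC)c(OC)c1 | intermediate
17 | methyl (Z)-3-(5-ethoxy-2,3-dimethoxyphenoxy)-3-(3,4,5-trimethoxyphenyl)acrylate | CCOc1cc(OC)c(OC)c(O/C(=C\C(=O)OC)c2cc(OC)c(OC)c(OC)c2)c1 | intermediate
18 | (Z)-3-(5-ethoxy-2,3-dimethoxyphenoxy)-3-(3,4,5-trimethoxyphenyl)acrylic acid | CCOc1cc(OC)c(OC)c(O/C(=C\C(=O)O)c2cc(OC)c(OC)c(OC)c2)c1 | intermediate
19 | 5-ethoxy-7,8-dimethoxy-2-(3,4,5-trimethoxyphenyl)-4H-chromen-4-one | CCOc1cc(OC)c(OC)c2oc(-c3cc(OC)c(OC)c(OC)c3)cc(=O)c12 | intermediate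
20 | 2,3-epoxy-5-ethoxy-7,8-dimethoxy-2-(3,4,5-trimethoxyphenyl)chroman-4-one (racemic, epoxide necessarily cis-fused) | CCOc1cc(OC)c(OC)c2OC3(c4cc(OC)c(OC)c(OC)c4)OC3C(=O)c12 | intermediate
21 | 5-ethoxy-3-hydroxy-7,8-dimethoxy-2-(3,4,5-trimethoxyphenyl)-4H-chromen-4-one | CCOc1cc(OC)c(OC)c2oc(-c3cc(OC)c(OC)c(OC)c3)c(O)c(=O)c12 | intermediate
22 | 3,5-dihydroxy-7,8-dimethoxy-2-(3,4,5-trimethoxyphenyl)-4H-chromen-4-one (3,5-dihydroxy-7,8,3',4',5'-pentamethoxyflavone) | COc1cc(-c2oc3c(OC)c(OC)cc(O)c3c(=O)c2O)cc(OC)c1OC | target

## Step count and least certain steps

Total: 10 steps. Longest linear sequence: 9 steps (1, 2, 3, 4, 6, 7, 8, 9, 10); step 5 is a one-step side branch.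

**Step 4 (key step).** The most likely failure is poor capture of the ketene. Vinylketene 9 must find volatile 8 in a bimolecular step, and if that is slow it can dimerize or acylate the phenol already formed. Ring opening of 10 can also stall, and the electron-rich products can be degraded by further irradiation. The reactivity of a doubly methoxylated vinylketene has no direct precedent. More alkyne, a longer thermal stage and methanolic KOH treatment of the crude product (to release any acylated phenol) are the first remedies. The fallback changes the approach and takes ring A from an aromatic precursor. It sets out from no numbered compound (1 to 8 are bypassed) and comes back to the route at 13. Purchased 3-hydroxy-4,5-dimethoxybenzaldehyde F1 would be benzylated (BnBr, K2CO3, DMF) to 3-(benzyloxy)-4,5-dimethoxybenzaldehyde F2. Baeyer–Villiger oxidation with mCPBA in CH2Cl2 would give 3-(benzyloxy)-4,5-dimethoxyphenyl formate F3, which would be methanolysed without isolation (K2CO3, MeOH) to 3-(benzyloxy)-4,5-dimethoxyphenol F4. Ethylation (EtI, K2CO3, DMF) would give 1-(benzyloxy)-5-ethoxy-2,3-dimethoxybenzene F5, and hydrogenolysis (H2, Pd/C, EtOAc) would give 13.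

**Step 3.** The most likely failure is decomposition during activation: addition of HCl across the enol ether while the acid chloride forms, or dipolar cycloaddition of the diazoalkane to the conjugated alkene. The fallback sets out from 5 and comes back at 7, and replaces acylation of a diazoalkane by diazo transfer to a methyl ketone. Acid 5 would be converted with carbonyldiimidazole and MeNHOMe·HCl into (Z)-N,2,3-trimethoxy-N-methylprop-2-enamide F6. MeMgBr in THF at −78 to 0 °C would give (Z)-3,4-dimethoxybut-3-en-2-one F7. Kinetic deprotonation with LiN(SiMe3)2 at −78 °C and trapping with CF3CO2CH2CF3 would give (Z)-1,1,1-trifluoro-5,6-dimethoxyhex-5-ene-2,4-dione F8, not isolated. 4-Acetamidobenzenesulfonyl azide, Et3N and water in MeCN would then transfer the diazo group with loss of the trifluoroacetyl group and give 7.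

**Step 9.** The most likely failure is oxidation in the wrong place or none at all: epoxidation of the electron-poor C2=C3 bond is slow, so hydroxylation of the alkoxyarenes can compete, and hydrolytic opening of the epoxide can lead to ring C cleavage. The fallback sets out from 19 and comes back at 21 and uses a carbanion in place of an electrophilic oxidant. Deprotonation of C3–H with LiN(iPr)2 in THF at −78 °C and trapping with B(OMe)3 would give dimethyl [5-ethoxy-7,8-dimethoxy-4-oxo-2-(3,4,5-trimethoxyphenyl)-4H-chromen-3-yl]boronate F9, not isolated. Oxidation with H2O2 and AcOH would give 21.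

**Step 10.** The most likely failure is loss of selectivity in the ether cleavage. The free 3-hydroxyl binds boron first at C4=O, and an ethyl group leaves more slowly than a methyl, so the crowded 4'- or 8-methyl ethers may begin to cleave before O5 is free. The fallback sets out from 19 and comes back at 22; it dealkylates before the C3 oxidation, when C4=O and O5 are the only chelating pair. BCl3 on 19 would give 5-hydroxy-7,8-dimethoxy-2-(3,4,5-trimethoxyphenyl)-4H-chromen-4-one F10. Acetylation (Ac2O, pyridine, DMAP) would give 7,8-dimethoxy-4-oxo-2-(3,4,5-trimethoxyphenyl)-4H-chromen-5-yl acetate F11. Dimethyldioxirane, then catalytic p-TsOH, would pass through 2,3-epoxy-7,8-dimethoxy-4-oxo-2-(3,4,5-trimethoxyphenyl)chroman-5-yl acetate F12, not isolated, to 3-hydroxy-7,8-dimethoxy-4-oxo-2-(3,4,5-trimethoxyphenyl)-4H-chromen-5-yl acetate F13. K2CO3 in MeOH under argon would remove the acetate and give 22.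

## Further compounds

F1 | step 4 | 3-hydroxy-4,5-dimethoxybenzaldehyde | COc1cc(C=O)cc(O)c1OC
F2 | step 4 | 3-(benzyloxy)-4,5-dimethoxybenzaldehyde | COc1cc(C=O)cc(OCc2ccccc2)c1OC
F3 | step 4 | 3-(benzyloxy)-4,5-dimethoxyphenyl formate | COc1cc(OC=O)cc(OCc2ccccc2)c1OC
F4 | step 4 | 3-(benzyloxy)-4,5-dimethoxyphenol | COc1cc(O)cc(OCc2ccccc2)c1OC
F5 | step 4 | 1-(benzyloxy)-5-ethoxy-2,3-dimethoxybenzene | CCOc1cc(OC)c(OC)c(OCc2ccccc2)c1
F6 | step 3 | (Z)-N,2,3-trimethoxy-N-methylprop-2-enamide | CO/C=C(\OC)C(=O)N(C)OC
F7 | step 3 | (Z)-3,4-dimethoxybut-3-en-2-one | CO/C=C(\OC)C(C)=O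
F8 | step 3 | (Z)-1,1,1-trifluoro-5,6-dimethoxyhex-5-ene-2,4-dione | CO/C=C(\OC)C(=O)CC(=O)C(F)(F)F
F9 | step 9 | dimethyl [5-ethoxy-7,8-dimethoxy-4-oxo-2-(3,4,5-trimethoxyphenyl)-4H-chromen-3-yl]boronate | CCOc1cc(OC)c(OC)c2oc(-c3cc(OC)c(OC)c(OC)c3)c(B(OC)OC)c(=O)c12
F10 | step 10 | 5-hydroxy-7,8-dimethoxy-2-(3,4,5-trimethoxyphenyl)-4H-chromen-4-one | COc1cc(-c2cc(=O)c3c(O)cc(OC)c(OC)c3o2)cc(OC)c1OC
F11 | step 10 | 7,8-dimethoxy-4-oxo-2-(3,4,5-trimethoxyphenyl)-4H-chromen-5-yl acetate | COc1cc(-c2cc(=O)c3c(OC(C)=O)cc(OC)c(OC)c3o2)cc(OC)c1OC
F12 | step 10 | 2,3-epoxy-7,8-dimethoxy-4-oxo-2-(3,4,5-trimethoxyphenyl)chroman-5-yl acetate (racemic) | COc1cc(cc(OC)c1OC)C12OC1C(=O)c1c(OC(C)=O)cc(OC)c(OC)c1O2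
F13 | step 10 | 3-hydroxy-7,8-dimethoxy-4-oxo-2-(3,4,5-trimethoxyphenyl)-4H-chromen-5-yl acetate | COc1cc(-c2oc3c(OC)c(OC)cc(OC(C)=O)c3c(=O)c2O)cc(OC)c1OC
A1 | alternative 1 | 3-(benzyloxy)-5,7,8-trimethoxy-2-(3,4,5-trimethoxyphenyl)-4H-chromen-4-one | COc1cc(OC)c2c(=O)c(OCc3ccccc3)c(-c3cc(OC)c(OC)c(OC)c3)oc2c1OC
A2 | alternative 1 | 2-(benzyloxy)-1-(2,4,5-trimethoxyphenyl)-3-(3,4,5-trimethoxyphenyl)propane-1,3-dione (racemic) | COc1cc(OC)c(OC)cc1C(=O)C(OCc1ccccc1)C(=O)c1cc(OC)c(OC)c(OC)c1
A3 | alternative 1 | 1,2,4-trimethoxybenzene | COc1ccc(OC)c(OC)c1
A4 | alternative 2 | 5,7,8-trimethoxy-2-(3,4,5-trimethoxyphenyl)-4H-chromen-4-one | COc1cc(OC)c2c(=O)cc(-c3cc(OC)c(OC)c(OC)c3)oc2c1OC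
A5 | alternative 2 | (Z)-3-(2,3,5-trimethoxyphenoxy)-3-(3,4,5-trimethoxyphenyl)acrylic acid | COc1cc(OC)c(OC)c(O/C(=C\C(=O)O)c2cc(OC)c(OC)c(OC)c2)c1
A6 | alternative 2 | 2,3,5-trimethoxyphenol | COc1cc(O)c(OC)c(OC)c1
A7 | alternative 3 | 3-hydroxy-5,7,8-trimethoxy-2-(3,4,5-trimethoxyphenyl)-4H-chromen-4-one | COc1cc(OC)c2c(=O)c(O)c(-c3cc(OC)c(OC)c(OC)c3)oc2c1OC
A8 | alternative 3 | (Z)-4,6,7-trimethoxy-2-(3,4,5-trimethoxybenzylidene)benzofuran-3(2H)-one | COc1cc(OC)c2c(c1OC)O/C(=C\c1cc(OC)c(OC)c(OC)c1)C2=O
A9 | alternative 3 | 2-bromo-2-[bromo(3,4,5-trimethoxyphenyl)methyl]-4,6,7-trimethoxybenzofuran-3(2H)-one (racemic diastereomers) | COc1cc(OC)c2c(c1OC)OC(Br)(C(Br)c1cc(OC)c(OC)c(OC)c1)C2=O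
A10 | alternative 3 | 4,6,7-trimethoxybenzofuran-3(2H)-one | COc1cc(OC)c2c(c1OC)OCC2=O
A11 | alternative 3 | 3,4,5-trimethoxybenzaldehyde | COc1cc(C=O)cc(OC)c1OC
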